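(The constants used here are assumed; no experiment stands behind them.)

E is the species I follow: J turns into it, and G, which reaches the solution from solid X by way of Q, binds it as E.G.

- Wednesday's: J 20 mM; X 2.00 equiv; temperature 90 °C; time 2.0 min
- Friday's: J 20 mM; X 2.00 equiv; temperature 110 °C; time 2.0 min

    X ⇌ Q, rate k1*(cs1 - [Q]) while solid is left; crystals form when [Q] > cs1 (cs1 = 15 mM, k1 = 0.0070 s⁻¹)
    E + G → E.G (k2 = 13 L mol⁻¹ s⁻¹, Ea2 = 64.0 kJ mol⁻¹)
    J → E (k3 = 0.023 s⁻¹, Ea3 = 101 kJ mol⁻¹)
    Q → G (k4 = 0.0070 s⁻¹, Ea4 = 103 kJ mol⁻¹)
    (constants at 90 °C)

- solid, in amounts per volume of the solution: X
- the constants hold at 90 °C; other temperatures follow from the activation energies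
- at the start none of X is in solution

* which of these there is most of at the end, counted by the J in it, Wednesday's (J / E.G / E)
* which of these there is most of at the end, counted by the J in it, Friday's (J / E.G / E)
* amount of the one of these that there is most of at the end, in percent of the J charged, Wednesday's
* amount of the one of these that there is most of at the end, in percent of the J charged, Friday's

I count turnovers, in lifetimes of each stretch. J lives through 2.76 lifetimes in Wednesday's flask, which leaves 6.33%. At 110 °C, k3 rises to 0.132 s⁻¹, so in Friday's flask J lives through 15.8 and its rest is negligible.

Q relaxes towards the level k1·cs1/(k1+k4) with the lifetime 1/(k1+k4), and while it does so it makes G at k4[Q]. Step 1 is given no activation energy, so on this stretch temperature enters through k4, which reaches 0.0415 s⁻¹ on Friday's. That gives lifetimes of 71.4 s on Wednesday's and 20.6 s on Friday's.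

Integrating k4[Q] over the run gives 3.25 mM on Wednesday's and 8.94 mM on Friday's. I call this amount of G made by the end of the run the delivered G. With k2 as given, a G meeting E at the full charge lasts about 3.85 s, shorter than either lifetime of Q, so I expect E.G to follow this supply, with delivered G as its ceiling. On Friday's, where k4 stands above k1, I take the dissolving of X as the rate-limiting step of that supply.

Now the settings, by hand. Time adds 5.39 mM min⁻¹ to Friday's delivered G for each further minute. The charge of J does not appear in delivered G; it is merely the divisor of the share. X does not appear either, since its 40.0 mM stands far above the delivered amount. Temperature takes E from 77.4% on Wednesday's to 55.3% on Friday's, and I commit to E leading in both.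

The forecast gives E at 78.5% on Wednesday's and E at 56.4% on Friday's, on the ground that capture “is limited by the slow dissolution of X”.

Wednesday's flask gives E at 78.5%. Friday's flask gives E at 56.3%. Friday's E.G is 43.7% of the charge, or 8.74 mM, and my delivered 8.94 mM stands above that by about the 0.199 mM of G still free. Moved one at a time by the same factor, temperature apart, the settings shift Friday's E by up to these amounts: time (16 points), then J (12 points), then X (under 0.05 points).

The difference in temperature may be called the main reason for the gap in E between the two flasks: Friday's flask brought back to Wednesday's temperature ends with E at 78.5% instead of 56.3%, a move of 22 percentage points.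

Take Friday's flask with 50 mM of J, equivalents and time held. Delivered G stays 8.94 mM, so I reckon E.G at 17.9% and E at 82.1%; that flask gives 17.8% and 82.2%.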